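**Retrosynthetic overview**

1. Labels: ring A = trimethoxyphenyl ring, ring B = 1,4-dioxane ring, ring C = benzo ring carrying OMe and the enal; C7 = aryl-bearing carbon of ring B, C8 = methyl-bearing carbon; O-4′ and O-5′ = the ring C oxygens on C8 and C7. Target 14 ⇐ aldehyde 13 (Wittig two-carbon homologation) ⇐ phenol 12 (O-methylation at C4 of ring A).
2. Key disconnection, C7–O-5′: 12 ⇐ bisphenol 10, in which C7 is a plain CH2. Ag2O dehydrogenates ring A to para-quinone methide 11, and O-5′ closes ring B on C7 in the same flask, creating the C7 stereocentre trans to the C8 methyl group.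
3. Enabling feature: the oxygen on C4 of ring A is para to the benzylic carbon C7. Kept as a free OH until after the key step, it lets ring A be oxidised to a quinone methide whose exocyclic carbon is C7, while O-5′ of ring C sits in position for a 6-exo closure.
4. 10 ⇐ Mitsunobu etherification (C8–O-4′, inversion) of (R)-alcohol 5 with phenol 8, then double debenzylation; 5 ⇐ aryl Grignard 4 + (R)-propylene oxide 3; 8 ⇐ 5-hydroxyvanillin 6.
5. Ring order: rings A and C are bought as benzene rings; ring B is the only ring made and is closed in step 6.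

Key step: step 6

Remark on the chemistry: the target is read as the trans-(2S,3S)-2,3-dihydro-1,4-benzodioxine (C7 S, C8 S), so C8 must be (S) before ring closure; compounds 1, 3 and 6 are taken as purchasable.

**Route**

Step 1
Reactants: 1 4-bromo-2,6-dimethoxyphenol
Product: 2 2-(benzyloxy)-5-bromo-1,3-dimethoxybenzene
Conditions: BnBr, K2CO3, DMF, rt → 60 °C
Reagents that add atoms: benzyl bromide, BrCc1ccccc1
Why: Williamson ether synthesis, in which the phenoxide of 1 is benzylated by SN2 so that the ring A phenol is masked for the Grignard step and can later be freed by hydrogenolysis.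

Step 2
Reactants: 2 2-(benzyloxy)-5-bromo-1,3-dimethoxybenzene; 3 (R)-propylene oxide
Product: 5 (2R)-1-[4-(benzyloxy)-3,5-dimethoxyphenyl]propan-2-ol, via arylmagnesium bromide 4 (not isolated)
Conditions: Mg, THF, 50 °C; then CuI (10 mol%), 3, −30 → 0 °C; aq NH4Cl
Reagents that add atoms: none
Why: Grignard formation followed by CuI-catalysed epoxide opening at the unsubstituted CH2 carbon of 3, so the epoxide stereocentre is not touched and is carried over as the (R)-carbinol.

Step 3
Reactants: 6 5-hydroxyvanillin (3,4-dihydroxy-5-methoxybenzaldehyde)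
Product: 8 3-(benzyloxy)-4-hydroxy-5-methoxybenzaldehyde, via disodium dianion 7 (not isolated)
Conditions: NaH (2.2 equiv), DMSO, rt; BnBr (1.0 equiv), rt; aq HCl
Reagents that add atoms: benzyl bromide, BrCc1ccccc1
Why: Regioselective dianion alkylation, in which the 4-phenoxide of 7 is delocalised into the para-formyl group and flanked on both sides, so one equivalent of benzyl bromide should react at the more nucleophilic, less hindered 3-phenoxide.

Step 4
Reactants: 5 (2R)-1-[4-(benzyloxy)-3,5-dimethoxyphenyl]propan-2-ol; 8 3-(benzyloxy)-4-hydroxy-5-methoxybenzaldehyde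
Product: 9 3-(benzyloxy)-4-{[(2S)-1-[4-(benzyloxy)-3,5-dimethoxyphenyl]propan-2-yl]oxy}-5-methoxybenzaldehyde
Conditions: PPh3, DIAD, THF (1 M), 0 °C → rt
Reagents that add atoms: none
Why: Mitsunobu etherification, in which the acidic para-formyl phenol of 8 (its only free OH) displaces the alkoxyphosphonium derived from 5 by SN2 with inversion, which sets the (S) configuration at C8.

Step 5
Reactants: 9 3-(benzyloxy)-4-{[(2S)-1-[4-(benzyloxy)-3,5-dimethoxyphenyl]propan-2-yl]oxy}-5-methoxybenzaldehyde
Product: 10 3-hydroxy-4-{[(2S)-1-(4-hydroxy-3,5-dimethoxyphenyl)propan-2-yl]oxy}-5-methoxybenzaldehyde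
Conditions: H2 (1 atm), Pd/C (10 wt%), EtOAc, rt
Reagents that add atoms: none
Why: Catalytic hydrogenolysis should cleave both benzyl aryl ethers faster than it reduces the electron-rich aryl aldehyde, and the C8–O-4′ bond is a homobenzylic alkyl aryl ether that is not cleaved, so C8 is untouched.

Step 6
Reactants: 10 3-hydroxy-4-{[(2S)-1-(4-hydroxy-3,5-dimethoxyphenyl)propan-2-yl]oxy}-5-methoxybenzaldehyde
Product: 12 (2S,3S)-3-(4-hydroxy-3,5-dimethoxyphenyl)-8-methoxy-2-methyl-2,3-dihydro-1,4-benzodioxine-6-carbaldehyde, via para-quinone methide 11 (not isolated)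
Conditions: Ag2O (1.5 equiv), dry CH2Cl2, rt, dark
Reagents that add atoms: none
Why: Ag2O should oxidise the ring A phenol through its phenoxyl radical to para-quinone methide 11 with loss of one C7–H, which turns the unfunctionalised C7 into an electrophile, and the ring C hydroxyl O-5′ then adds to C7 in an oxa-1,6-conjugate addition that rearomatises ring A. The closest known reaction types are the Ag2O dehydrogenation of 4-alkyl-2,6-dimethoxyphenols to para-quinone methides that cyclise onto tethered nucleophiles, and the quinone methide ring closure that ends the biomimetic oxidative coupling to 1,4-benzodioxane neolignans. Ring B closes in the 6-exo-trig mode, since O-5′ attacks the exocyclic terminus of the C7=C1 bond of ring A. The new C7 stereocentre is controlled by C8: in the rotamer of 11 with C8–H eclipsing the exocyclic double bond (minimal A(1,3) strain) the tethered oxygen reaches the C7 face anti to the methyl group, which should give the trans-diequatorial (2S,3S) product, also the thermodynamically preferred isomer. The step needs chemoselective oxidation of ring A, secured because only ring A is a 2,6-dimethoxyphenol with a para benzylic C–H, whereas the ring C phenol is deactivated by the formyl group, has no para-alkyl group and can act only as the nucleophile. It also needs cyclisation to outrun tautomerisation of 11 to the enol ether, which the six-atom tether should secure.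

Step 7
Reactants: 12 (2S,3S)-3-(4-hydroxy-3,5-dimethoxyphenyl)-8-methoxy-2-methyl-2,3-dihydro-1,4-benzodioxine-6-carbaldehyde
Product: 13 (2S,3S)-8-methoxy-2-methyl-3-(3,4,5-trimethoxyphenyl)-2,3-dihydro-1,4-benzodioxine-6-carbaldehyde
Conditions: MeI, K2CO3, DMF, rt
Reagents that add atoms: iodomethane, CI
Why: Williamson O-methylation of the only remaining phenol under mild base, which leaves the non-enolisable aryl aldehyde and both ring B stereocentres untouched and removes the free phenol through which ring B could reopen.

Step 8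
Reactants: 13 (2S,3S)-8-methoxy-2-methyl-3-(3,4,5-trimethoxyphenyl)-2,3-dihydro-1,4-benzodioxine-6-carbaldehyde
Product: 14 (2E)-3-[(2S,3S)-8-methoxy-2-methyl-3-(3,4,5-trimethoxyphenyl)-2,3-dihydro-1,4-benzodioxin-6-yl]prop-2-enal
Conditions: Ph3P=CHCHO (1.2 equiv), toluene, 80 °C
Reagents that add atoms: (triphenylphosphoranylidene)acetaldehyde, O=CC=P(c1ccccc1)(c1ccccc1)c1ccccc1
Why: Wittig reaction with the stabilised formylmethylene ylide, which adds the two carbons and should give the (E)-enal, under neutral conditions that cannot affect ring B.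

**Compound list**

1 | 4-bromo-2,6-dimethoxyphenol | COc1cc(Br)cc(OC)c1O | starting material
2 | 2-(benzyloxy)-5-bromo-1,3-dimethoxybenzene | COc1cc(Br)cc(OC)c1OCc1ccccc1 | intermediate
3 | (R)-propylene oxide | C[C@@H]1CO1 | starting material
4 | [4-(benzyloxy)-3,5-dimethoxyphenyl]magnesium bromide | COc1cc([Mg]Br)cc(OC)c1OCc1ccccc1 | intermediate
5 | (2R)-1-[4-(benzyloxy)-3,5-dimethoxyphenyl]propan-2-ol | C[C@@H](O)Cc1cc(OC)c(OCc2ccccc2)c(OC)c1 | intermediate
6 | 5-hydroxyvanillin (3,4-dihydroxy-5-methoxybenzaldehyde) | COc1cc(C=O)cc(O)c1O | starting material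
7 | disodium 5-formyl-3-methoxybenzene-1,2-diolate | COc1cc(C=O)cc([O-])c1[O-].[Na+].[Na+] | intermediate
8 | 3-(benzyloxy)-4-hydroxy-5-methoxybenzaldehyde | COc1cc(C=O)cc(OCc2ccccc2)c1O | intermediate
9 | 3-(benzyloxy)-4-{[(2S)-1-[4-(benzyloxy)-3,5-dimethoxyphenyl]propan-2-yl]oxy}-5-methoxybenzaldehyde | C[C@@H](Cc1cc(OC)c(OCc2ccccc2)c(OC)c1)Oc1c(OC)cc(C=O)cc1OCc1ccccc1 | intermediate
10 | 3-hydroxy-4-{[(2S)-1-(4-hydroxy-3,5-dimethoxyphenyl)propan-2-yl]oxy}-5-methoxybenzaldehyde | C[C@@H](Cc1cc(OC)c(O)c(OC)c1)Oc1c(OC)cc(C=O)cc1O | intermediate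
11 | 4-{[(2S)-1-(3,5-dimethoxy-4-oxocyclohexa-2,5-dien-1-ylidene)propan-2-yl]oxy}-3-hydroxy-5-methoxybenzaldehyde (para-quinone methide) | C[C@@H](C=C1C=C(OC)C(=O)C(OC)=C1)Oc1c(OC)cc(C=O)cc1O | intermediate
12 | (2S,3S)-3-(4-hydroxy-3,5-dimethoxyphenyl)-8-methoxy-2-methyl-2,3-dihydro-1,4-benzodioxine-6-carbaldehyde | COc1cc([C@@H]2Oc3cc(C=O)cc(OC)c3O[C@H]2C)cc(OC)c1O | intermediate
13 | (2S,3S)-8-methoxy-2-methyl-3-(3,4,5-trimethoxyphenyl)-2,3-dihydro-1,4-benzodioxine-6-carbaldehyde | COc1cc([C@@H]2Oc3cc(C=O)cc(OC)c3O[C@H]2C)cc(OC)c1OC | intermediate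
14 | (2E)-3-[(2S,3S)-8-methoxy-2-methyl-3-(3,4,5-trimethoxyphenyl)-2,3-dihydro-1,4-benzodioxin-6-yl]prop-2-enal | COc1cc([C@@H]2Oc3cc(/C=C/C=O)cc(OC)c3O[C@H]2C)cc(OC)c1OC | target

**Step count and risks**

Total step count: 8. Longest linear sequence: 7 steps (steps 1, 2, 4, 5, 6, 7, 8).

Steps most likely to fail:

Step 6. The quinone methide may tautomerise to the enol ether before it is trapped (which would erase the C8 stereocentre), may be attacked by a phenol of a second molecule (oligomerisation), or the product phenol may be oxidised further; facial selectivity at C7 may also be incomplete. The fallback replaces the dehydrogenation by the intermolecular oxidative cross-coupling known for benzodioxane neolignans, and sets out from compound 6. 5-Hydroxyvanillin 6 and commercial (E)-2,6-dimethoxy-4-(prop-1-en-1-yl)phenol F1 would be treated with Ag2O in benzene–acetone at rt. Coupling of the propenyl β-carbon to O-4′ should give a quinone methide of the same type, which closes by the same 6-exo addition of O-5′ to C7. This should give the racemic trans-benzodioxane, that is, compound 12 together with its enantiomer (2R,3R)-3-(4-hydroxy-3,5-dimethoxyphenyl)-8-methoxy-2-methyl-2,3-dihydro-1,4-benzodioxine-6-carbaldehyde F2. Preparative chromatography on a chiral stationary phase would separate the two, and the route is rejoined at compound 12.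

Step 4. The redox condensation may stall at the doubly ortho-substituted phenol, and the activated secondary alcohol may eliminate towards the conjugated propenylarene. The fallback separates activation from substitution and sets out from compound 5. Alcohol 5 would be converted with MsCl and Et3N in CH2Cl2 at 0 °C into (2R)-1-[4-(benzyloxy)-3,5-dimethoxyphenyl]propan-2-yl methanesulfonate F3. The isolated sulfonate would then be displaced by the cesium phenoxide of 8 (Cs2CO3, DMF, 60 °C) in an SN2 reaction with inversion, and the route is rejoined at compound 9.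

Step 8. The ylide may react sluggishly with the electron-rich aryl aldehyde and may homologate the product enal a second time to the dienal. The fallback builds the enal by olefination to the ester and redox adjustment, and sets out from compound 13. A Horner–Wadsworth–Emmons reaction (triethyl phosphonoacetate, NaH, THF, 0 °C) should give ethyl (2E)-3-[(2S,3S)-8-methoxy-2-methyl-3-(3,4,5-trimethoxyphenyl)-2,3-dihydro-1,4-benzodioxin-6-yl]prop-2-enoate F4. Reduction with i-Bu2AlH in CH2Cl2 at −78 °C should give (2E)-3-[(2S,3S)-8-methoxy-2-methyl-3-(3,4,5-trimethoxyphenyl)-2,3-dihydro-1,4-benzodioxin-6-yl]prop-2-en-1-ol F5. Allylic oxidation with MnO2 in CH2Cl2 at rt then rejoins the route at compound 14.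

**Further compounds**

F1 | step 6 | (E)-2,6-dimethoxy-4-(prop-1-en-1-yl)phenol | C/C=C/c1cc(OC)c(O)c(OC)c1
F2 | step 6 | (2R,3R)-3-(4-hydroxy-3,5-dimethoxyphenyl)-8-methoxy-2-methyl-2,3-dihydro-1,4-benzodioxine-6-carbaldehyde | COc1cc([C@H]2Oc3cc(C=O)cc(OC)c3O[C@@H]2C)cc(OC)c1O
F3 | step 4 | (2R)-1-[4-(benzyloxy)-3,5-dimethoxyphenyl]propan-2-yl methanesulfonate | C[C@@H](OS(C)(=O)=O)Cc1cc(OC)c(OCc2ccccc2)c(OC)c1
F4 | step 8 | ethyl (2E)-3-[(2S,3S)-8-methoxy-2-methyl-3-(3,4,5-trimethoxyphenyl)-2,3-dihydro-1,4-benzodioxin-6-yl]prop-2-enoate | COc1cc([C@@H]2Oc3cc(/C=C/C(=O)OCC)cc(OC)c3O[C@H]2C)cc(OC)c1OC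
F5 | step 8 | (2E)-3-[(2S,3S)-8-methoxy-2-methyl-3-(3,4,5-trimethoxyphenyl)-2,3-dihydro-1,4-benzodioxin-6-yl]prop-2-en-1-ol | COc1cc([C@@H]2Oc3cc(/C=C/CO)cc(OC)c3O[C@H]2C)cc(OC)c1OC
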